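A direct plan would copy the squalene-type biogenesis: a linear diepoxy enol silane A1, carrying a linalool-derived chlorocyclopentanol at its end, would be folded in one flask to keto diol A2 by an epoxonium/enol-silane cascade (oxepane, cyclohexane) and a silver-triggered cation–olefin closure (cycloheptene); methyllithium addition and a singlet-oxygen ene reaction/epoxidation would finish.
Weak point 1, the closure of the cycloheptene by 7-endo attack of a tertiary cation on a trisubstituted olefin: it would fight entropy and E1 loss of HCl, and C14 and the position of the new double bond would be poorly controlled.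
Weak point 2, the atom-transfer radical cyclization of linalool to cyclopentanol A3: it would set C19 in the wrong sense, so a dehydration/re-hydration pair would be needed to correct it, and the sulfone used to join the halves would be put on and taken off without building anything.
Weak point 3, the final ene reaction/epoxidation on the unprotected triol: three kinds of allylic hydrogen and two faces would compete on the most advanced intermediate, where C14, C15 and C16 are set at once.

**Retrosynthetic overview**
The cycloheptane (C14–C15–C16–C17–C18–C22–C23) is read as a masked 2-methyl-1,3-dione (C14=O and C16=O flanking C15, next to the quaternary C23). It is never closed as a seven-membered ring: C15–C16 are inserted into the C14–C17 bond of a diquinane by ketene [2+2] cycloaddition and strain-driven opening of the cyclobutanone.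
The diquinane comes in one step from a Pauson–Khand reaction of (R)-dehydrolinalool silyl ether (bonds C18–C22, C17–C14, C14–C23). C19 is taken unchanged from a Sharpless epoxide of geraniol, so no correction of C19 is planned.
Left half: the cyclohexane comes first (desymmetrizing rhodium-catalysed vinyl addition to p-benzoquinone monoketal sets C11, two α′-alkylations set C6), then the oxepane (7-endo opening of a Shi epoxide by the C7 hydroxyl), then the C10 carbinol.
Union: the C13 alkyllithium adds to the C14 carbonyl of the vinylogous ester (Stork–Danheiser) and gives the C14=C15–C16=O enone directly; reagent-controlled reduction at C16 and hydroxyl-directed epoxidation then set C14, C15 and C16. There is no cation–olefin seven-ring closure, no sulfone linker and no late ene reaction.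
Ring order: cyclopentane and cyclopentanone together, then cycloheptane by expansion; cyclohexane (bought as the dienone), then oxepane.

Key step: step 7

Remark: atoms are numbered O1, C2 (CMe2), C3 (CHOH), C4, C5, C6 (CMe), C7 (CH–O) in the oxepane; C6–C11 in the cyclohexane (C10 = C(Me)OH); C12–C13 in the linker; C14 (epoxide, bears C13), C15 (epoxide, Me), C16 (CHOH), C17, C18, C22, C23 (CMe2) in the cycloheptane; C18–C22 in the cyclopentane (C19 = C(Me)OH). It is assumed that the (S)-BINAP–rhodium catalyst attacks the dienone of step 10 with the facial sense known for cyclohexenone.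

**Right half (steps 1–9)**

Step 1
Reactants: 1 geraniol
Product: 2 (2R,3R)-2,3-epoxygeraniol, [(2R,3R)-3-methyl-3-(4-methylpent-3-en-1-yl)oxiran-2-yl]methanol
Conditions: Ti(OiPr)4 (5 mol %), D-(−)-diethyl tartrate (6 mol %), t-BuOOH, 4 Å MS, CH2Cl2, −20 °C
Reagents that add atoms: tert-butyl hydroperoxide, CC(C)(C)OO
Why: Sharpless asymmetric epoxidation touches only the allylic olefin, and the D-tartrate ligand should deliver oxygen to the face that gives the (3R) quaternary carbon, the future C19.

Step 2
Reactants: 2 (2R,3R)-2,3-epoxygeraniol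
Product: 3 (2R,3S)-3-(chloromethyl)-2-methyl-2-(4-methylpent-3-en-1-yl)oxirane
Conditions: PPh3, CCl4, NaHCO3, 70 °C
Reagents that add atoms: carbon tetrachloride, ClC(Cl)(Cl)Cl
Why: Appel chlorination replaces the primary hydroxyl under neutral conditions that leave the epoxide and the trisubstituted olefin alone.

Step 3
Reactants: 3 epoxy chloride
Product: 5 (R)-dehydrolinalool, (3R)-3,7-dimethyloct-6-en-1-yn-3-ol, via dilithium alkynide alkoxide 4 (not isolated)
Conditions: n-BuLi (3.3 equiv), THF, −78 → −30 °C; then aq. NH4Cl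
Reagents that add atoms: none
Why: Base-induced double elimination of a 2,3-epoxy chloride (deprotonation at CH2Cl opens the epoxide to a chlorovinyl alkoxide, which loses HCl) gives the terminal alkyne, and the tertiary C–O bond is never broken, so C19 keeps its configuration.

Step 4
Reactants: 5 (R)-dehydrolinalool
Product: 6 tert-butyl{[(3R)-3,7-dimethyloct-6-en-1-yn-3-yl]oxy}dimethylsilane
Conditions: t-BuMe2SiOSO2CF3, 2,6-lutidine, CH2Cl2, 0 °C → rt
Reagents that add atoms: tert-butyldimethylsilyl trifluoromethanesulfonate, CC(C)(C)[Si](C)(C)OS(=O)(=O)C(F)(F)F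
Why: Silylation of the tertiary propargylic alcohol with the silyl triflate gives a robust, bulky ether that protects C19–O up to step 18 and serves as the steric control element of step 5.

Step 5
Reactants: 6 silyl ether of (R)-dehydrolinalool
Product: 8 (5R,8R)-8-[(tert-butyldimethylsilyl)oxy]-4,4,8-trimethylbicyclo[3.3.0]oct-1-en-3-one (silyloxy group and H5 on the same face), via alkyne hexacarbonyldicobalt complex 7 (not isolated)
Conditions: Co2(CO)8 (1.1 equiv), CH2Cl2, rt; then N-methylmorpholine N-oxide (8 equiv), 0 °C → rt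
Reagents that add atoms: dicobalt octacarbonyl (one CO), O=C=[Co](=C=O)(=C=O)(=C=O)[Co](=C=O)(=C=O)(=C=O)=C=O
Why: Intramolecular Pauson–Khand [2+2+1] cycloaddition, in which the alkyne–Co2(CO)6 complex inserts the trisubstituted olefin and CO to forge C18–C22, C17–C14 and C14–C23 (both five-membered rings and the quaternary C23) in one step, the bulky silyloxy group at the propargylic C19 being expected to take the convex (exo) position of the forming cobaltacycle so that H22 is set cis to the C19 oxygen.

Step 6
Reactants: 8 bicyclic enone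
Product: 10 trimethylsilyl enol ether of 9 (enol ether C14=C17), via saturated ketone 9 (not isolated)
Conditions: H2 (1 atm), Pd/C, EtOAc, rt; filtration; then Me3SiOSO2CF3, Et3N, CH2Cl2, 0 °C
Reagents that add atoms: trimethylsilyl trifluoromethanesulfonate, C[Si](C)(C)OS(=O)(=O)C(F)(F)F
Why: Heterogeneous hydrogenation adds to the convex face of the enone (a trans-fused diquinane is out of reach), which sets H18 cis to H22, and soft enolization can only go toward C17 because C23 is quaternary.

Step 7
Reactants: 10 silyl enol ether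
Product: 13 8-[(tert-butyldimethylsilyl)oxy]-2,2,8-trimethylbicyclo[5.3.0]decane-3,5-dione (cis-fused; H18, H22 and O19 on one face), via dichlorocyclobutanone 11 (not isolated), via silyloxycyclobutanone 12 (not isolated)
Conditions: Cl2CHCOCl, Et3N, hexane, rt; then Zn, AcOH, H2O/i-PrOH, 0 → 60 °C
Reagents that add atoms: dichloroacetyl chloride, ClC(Cl)C(Cl)=O
Why: Dichloroketene, made in the flask, adds across the C14=C17 enol ether in a concerted, asynchronous [2+2] cycloaddition in which its carbonyl carbon bonds to the nucleophilic C17 and its CCl2 carbon to C14; zinc then removes both chlorines, and loss of the silyl group lets the cyclobutanol oxygen push out the C14–C17 bond (retro-aldol), releasing the strain of the four-membered ring and leaving the seven-membered 1,3-dione with C15 and C16 inserted. The closest known reaction is the reductive ring expansion of cyclopentanone silyl enol ethers to cycloheptane-1,3-diones. The only ring closed is the cyclobutane (by cycloaddition); the cycloheptane is not closed at all but arises by two-carbon ring expansion of the cyclopentanone. No stereocentre is created: C14 and C17 of the cycloadduct are transient, and C18, C19 and C22 are not touched. The step needs one regiochemistry only, which the substrate secures twice: the enol ether can exist only toward C17 (C23 is quaternary), and its polarization fixes the orientation of the ketene. The tertiary silyl ether at C19 survives acetic acid.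

Step 8
Reactants: 13 hydroazulene-1,3-dione
Product: 14 8-[(tert-butyldimethylsilyl)oxy]-2,2,4,8-tetramethylbicyclo[5.3.0]decane-3,5-dione (C15 epimers and enol)
Conditions: MeI (1.2 equiv), K2CO3, acetone, 50 °C
Reagents that add atoms: iodomethane, CI
Why: C-Alkylation of the 1,3-diketone enolate at the doubly activated C15, the only position between two carbonyls, installs the C15 methyl group.

Step 9
Reactants: 14 2-methyl-1,3-dione
Product: 15 8-[(tert-butyldimethylsilyl)oxy]-5-methoxy-2,2,4,8-tetramethylbicyclo[5.3.0]dec-4-en-3-one (vinylogous ester: C16–OMe, C15=C16, C14=O)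
Conditions: HC(OMe)3, MeOH, p-TsOH (cat.), rt
Reagents that add atoms: trimethyl orthoformate, COC(OC)OC
Why: Acid-catalysed vinylogous ester formation under equilibrating conditions puts the enol ether on the unhindered C16 carbonyl and leaves the C14 carbonyl, flanked by the gem-dimethyl C23, as the ketone that the union needs.

**Left half (steps 10–17)**

Step 10
Reactants: 16 4,4-dimethoxycyclohexa-2,5-dien-1-one
Product: 17 (5S)-5-ethenyl-4,4-dimethoxycyclohex-2-en-1-one
Conditions: CH2=CHBF3K (1.5 equiv), [Rh(cod)2]BF4 (3 mol %), (S)-BINAP (3.3 mol %), Et3N, toluene/H2O, 30 °C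
Reagents that add atoms: potassium vinyltrifluoroborate, [K+].F[B-](F)(F)C=C
Why: Hayashi–Miyaura rhodium-catalysed asymmetric conjugate addition of an alkenyltrifluoroborate desymmetrizes the achiral dienone (its two enone arms are homotopic), the chiral rhodium complex choosing the face that gives the future C11 with its two-carbon C12–C13 arm.

Step 11
Reactants: 17 vinyl enone
Product: 19 (5R,6R)-5-ethenyl-4,4-dimethoxy-6-methylcyclohex-2-en-1-one (mainly trans; C6 is re-enolized in step 12), via lithium dienolate 18 (not isolated)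
Conditions: LiN(iPr)2, THF, −78 °C; then MeI, −78 → −40 °C
Reagents that add atoms: iodomethane, CI
Why: Kinetic α′-deprotonation (C6 is the only enolizable carbon, the other α-carbon being vinylic) and methylation install the C6 methyl group, whose configuration does not matter at this stage.

Step 12
Reactants: 19 methyl enone; 20 5-iodo-2-methylpent-2-ene
Product: 22 (5R,6R)-5-ethenyl-4,4-dimethoxy-6-methyl-6-(4-methylpent-3-en-1-yl)cyclohex-2-en-1-one (vinyl cis to methyl), via lithium dienolate 21 (not isolated)
Conditions: LiN(iPr)2, THF/HMPA, −78 °C; then 20, −78 → −20 °C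
Reagents that add atoms: none
Why: Second α′-alkylation through the cross-conjugated lithium enolate, in which the iodide approaches C6 anti to the neighbouring C11 vinyl group, so that C5 ends trans and the methyl group cis to C12 as in the target, the enone olefin having served as a blocking group for C8.

Step 13
Reactants: 22 quaternary enone
Product: 24 3-ethenyl-4,4-dimethoxy-2-methyl-2-(4-methylpent-3-en-1-yl)cyclohexan-1-ol (hydroxyl, 2-methyl and vinyl on one face), via saturated ketone 23 (not isolated)
Conditions: LiBH(s-Bu)3, THF, −78 °C; then MeOH, NaBH4, −78 → 0 °C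
Reagents that add atoms: none
Why: Conjugate hydride reduction of the β-unsubstituted enone by the trialkylborohydride, then borohydride reduction of the ketone by axial attack anti to the axial C6 methyl group of the preferred chair (vinyl equatorial), which should give the equatorial C7 hydroxyl cis to the methyl group.

Step 14
Reactants: 24 cyclohexanol
Product: 25 2-{2-[(2R)-3,3-dimethyloxiran-2-yl]ethyl}-3-ethenyl-4,4-dimethoxy-2-methylcyclohexan-1-ol (ring configuration as in 24)
Conditions: D-fructose-derived Shi ketone (30 mol %), KHSO5 (as 2KHSO5·KHSO4·K2SO4), K2CO3, Bu4NHSO4, MeCN/(MeO)2CH2/aq. buffer pH 10.5, 0 °C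
Reagents that add atoms: potassium peroxymonosulfate, [K+].[O-]S(=O)(=O)OO
Why: Shi asymmetric epoxidation, in which the chiral dioxirane attacks only the trisubstituted olefin (the monosubstituted vinyl group is inert) through the spiro transition state and gives the (R) epoxide that fixes C3.

Step 15
Reactants: 25 hydroxy epoxide
Product: 27 6-ethenyl-3-hydroxy-2,2,5a-trimethyloctahydro-1-benzoxepin-7-one (trans-fused; C3, C6, C7, C11 as in the target), via oxepane ketal 26 (not isolated)
Conditions: camphorsulfonic acid (10 mol %), CH2Cl2, 0 °C; then acetone/H2O, rt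
Reagents that add atoms: water, O
Why: Acid-catalysed 7-endo epoxide opening, in which the equatorial C7 hydroxyl attacks the tertiary C2 (the carbon that best carries positive charge) while C3 keeps its oxygen and configuration, should give the trans-fused oxepane, and the mild aqueous acid then unmasks the C10 ketone.

Step 16
Reactants: 27 oxepane ketone
Product: 29 6-ethenyl-2,2,5a,7-tetramethyl-3,7-bis(trimethylsilyloxy)decahydro-1-benzoxepine (C10 oxygen axial, cis to the C6 methyl group), via diol 28 (not isolated)
Conditions: MeLi, CeCl3, THF, −78 °C; aqueous work-up; then Me3SiOSO2CF3, Et3N, CH2Cl2, −78 → 0 °C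
Reagents that add atoms: methyllithium, [Li]C; trimethylsilyl trifluoromethanesulfonate, C[Si](C)(C)OS(=O)(=O)C(F)(F)F
Why: 1,2-Addition of the weakly basic organocerium reagent (no enolization toward the α-vinyl C11) from the equatorial direction, the axial approach being blocked by the syn-axial C6 methyl group, gives the axial C10 hydroxyl, and both hydroxyls are then masked as trimethylsilyl ethers that fall off in step 18.

Step 17
Reactants: 29 bis(trimethylsilyl) ether
Product: 31 6-(2-iodoethyl)-2,2,5a,7-tetramethyl-3,7-bis(trimethylsilyloxy)decahydro-1-benzoxepine, via alkylzirconocene chloride 30 (not isolated)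
Conditions: Cp2Zr(H)Cl, THF, rt; then I2, 0 °C
Reagents that add atoms: iodine, II
Why: Hydrozirconation places zirconium at the terminal carbon of the only olefin, and iodinolysis of the C–Zr bond gives the primary iodide at C13 without touching the silyl ethers or the oxepane.

**Union and endgame (steps 18–20)**

Step 18
Reactants: 31 left-half iodide; 15 vinylogous ester
Product: 34 enone triol (C16 ketone, C14=C15 olefin, free C3, C10 and C19 hydroxyls), via alkyllithium 32 (not isolated), via lithium alkoxide adduct 33 (not isolated)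
Conditions: t-BuLi (2.1 equiv), Et2O/pentane, −78 °C; then 15, THF, −78 → 0 °C; then 48% aq. HF, MeCN, 0 °C → rt
Reagents that add atoms: water, O
Why: Iodine–lithium exchange gives the primary alkyllithium, which adds 1,2 to the C14 carbonyl of the vinylogous ester (Stork–Danheiser sequence, C13–C14 bond), and aqueous acid then ionizes the tertiary allylic alcohol, hydrolyses the enol ether to the transposed C14=C15–C16=O enone and removes all three silyl groups, no stereocentre being formed.

Step 19
Reactants: 34 enone triol
Product: 35 (16R)-allylic alcohol (tetrol with C14=C15 olefin)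
Conditions: (S)-Me-CBS oxazaborolidine (20 mol %), BH3·SMe2, THF, −20 °C; then MeOH
Reagents that add atoms: none
Why: Corey–Bakshi–Shibata reduction, in which the (S)-oxazaborolidine treats the tetrasubstituted alkenyl carbon C15 as the large group and the C17 methylene as the small group, should give the (16R) allylic alcohol under reagent control.

Step 20
Reactants: 35 allylic alcohol
Product: 36 CNP0203623.2
Conditions: VO(acac)2 (5 mol %), t-BuOOH, CH2Cl2, 0 °C → rt
Reagents that add atoms: tert-butyl hydroperoxide, CC(C)(C)OO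
Why: Hydroxyl-directed epoxidation, in which the vanadium alkoxide of the C16 hydroxyl delivers the peroxide oxygen to the same face of the tetrasubstituted C14=C15 olefin (syn delivery is the rule for cycloheptenols), sets C14 and C15 together and gives the target.

**Compound list**

1 | geraniol, (2E)-3,7-dimethylocta-2,6-dien-1-ol | CC(C)=CCC/C(C)=C/CO | starting material
2 | (2R,3R)-2,3-epoxygeraniol | CC(C)=CCC[C@@]1(C)O[C@@H]1CO | intermediate
3 | (2R,3S)-3-(chloromethyl)-2-methyl-2-(4-methylpent-3-en-1-yl)oxirane | CC(C)=CCC[C@@]1(C)O[C@@H]1CCl | intermediate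
4 | dilithium salt of 5 (lithium alkoxide and lithium acetylide) | [Li]C#C[C@](C)(O[Li])CCC=C(C)C | intermediate
5 | (R)-dehydrolinalool, (3R)-3,7-dimethyloct-6-en-1-yn-3-ol | C#C[C@](C)(O)CCC=C(C)C | intermediate
6 | tert-butyl{[(3R)-3,7-dimethyloct-6-en-1-yn-3-yl]oxy}dimethylsilane | C#C[C@](C)(O[Si](C)(C)C(C)(C)C)CCC=C(C)C | intermediate
7 | hexacarbonyldicobalt complex of the alkyne of 6 | O=C=[Co]12(=C=O)(=C=O)[Co]3(=C=O)(=C=O)(=C=O)[CH]1C23[C@](C)(O[Si](C)(C)C(C)(C)C)CCC=C(C)C | intermediate
8 | (5R,8R)-8-[(tert-butyldimethylsilyl)oxy]-4,4,8-trimethylbicyclo[3.3.0]oct-1-en-3-one | CC1(C)[C@@H]2CC[C@@](C)(O[Si](C)(C)C(C)(C)C)C2=CC1=O | intermediate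
9 | (1R,5R,6R)-6-[(tert-butyldimethylsilyl)oxy]-2,2,6-trimethylbicyclo[3.3.0]octan-3-one (cis-fused) | CC1(C)[C@@H]2CC[C@@](C)(O[Si](C)(C)C(C)(C)C)[C@@H]2CC1=O | intermediate
10 | trimethylsilyl enol ether of 9 (C14=C17) | CC1(C)[C@@H]2CC[C@@](C)(O[Si](C)(C)C(C)(C)C)[C@@H]2C=C1O[Si](C)(C)C | intermediate
11 | dichlorocyclobutanone cycloadduct of 10 (CCl2 on C14, C=O on C17; configuration at C14 and C17 of no consequence) | CC1(C)[C@@H]2CC[C@@](C)(O[Si](C)(C)C(C)(C)C)[C@@H]2C2C(=O)C(Cl)(Cl)C12O[Si](C)(C)C | intermediate
12 | dechlorinated silyloxycyclobutanone | CC1(C)[C@@H]2CC[C@@](C)(O[Si](C)(C)C(C)(C)C)[C@@H]2C2C(=O)CC12O[Si](C)(C)C | intermediate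
13 | 8-[(tert-butyldimethylsilyl)oxy]-2,2,8-trimethylbicyclo[5.3.0]decane-3,5-dione (cis-fused) | CC1(C)[C@@H]2CC[C@@](C)(O[Si](C)(C)C(C)(C)C)[C@@H]2CC(=O)CC1=O | intermediate
14 | 8-[(tert-butyldimethylsilyl)oxy]-2,2,4,8-tetramethylbicyclo[5.3.0]decane-3,5-dione (C15 epimers) | CC1(C)[C@@H]2CC[C@@](C)(O[Si](C)(C)C(C)(C)C)[C@@H]2CC(=O)C(C)C1=O | intermediate
15 | 8-[(tert-butyldimethylsilyl)oxy]-5-methoxy-2,2,4,8-tetramethylbicyclo[5.3.0]dec-4-en-3-one | CC1(C)[C@@H]2CC[C@@](C)(O[Si](C)(C)C(C)(C)C)[C@@H]2CC(OC)=C(C)C1=O | intermediate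
16 | 4,4-dimethoxycyclohexa-2,5-dien-1-one | COC1(OC)C=CC(=O)C=C1 | starting material
17 | (5S)-5-ethenyl-4,4-dimethoxycyclohex-2-en-1-one | C=C[C@@H]1CC(=O)C=CC1(OC)OC | intermediate
18 | lithium dienolate of 17 | C=C[C@@H]1C=C(O[Li])C=CC1(OC)OC | intermediate
19 | (5R,6R)-5-ethenyl-4,4-dimethoxy-6-methylcyclohex-2-en-1-one | C=C[C@@H]1[C@@H](C)C(=O)C=CC1(OC)OC | intermediate
20 | 5-iodo-2-methylpent-2-ene | CC(C)=CCCI | starting material
21 | lithium dienolate of 19 | C=C[C@@H]1C(C)=C(O[Li])C=CC1(OC)OC | intermediate
22 | (5R,6R)-5-ethenyl-4,4-dimethoxy-6-methyl-6-(4-methylpent-3-en-1-yl)cyclohex-2-en-1-one | C=C[C@@H]1[C@@](C)(CCC=C(C)C)C(=O)C=CC1(OC)OC | intermediate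
23 | saturated ketone from 22 | C=C[C@@H]1[C@@](C)(CCC=C(C)C)C(=O)CCC1(OC)OC | intermediate
24 | 3-ethenyl-4,4-dimethoxy-2-methyl-2-(4-methylpent-3-en-1-yl)cyclohexan-1-ol (OH, 2-Me and vinyl cis) | C=C[C@@H]1[C@@](C)(CCC=C(C)C)[C@H](O)CCC1(OC)OC | intermediate
25 | (R)-epoxide of 24 | C=C[C@@H]1[C@@](C)(CC[C@H]2OC2(C)C)[C@H](O)CCC1(OC)OC | intermediate
26 | oxepane ketal (7,7-dimethoxy analogue of 27) | CC1(C)O[C@@H]2CCC(OC)(OC)[C@H](C=C)[C@@]2(C)CC[C@H]1O | intermediate
27 | 6-ethenyl-3-hydroxy-2,2,5a-trimethyloctahydro-1-benzoxepin-7-one (trans-fused) | CC1(C)O[C@@H]2CCC(=O)[C@H](C=C)[C@@]2(C)CC[C@H]1O | intermediate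
28 | diol (C3 and C10 hydroxyls, C11 vinyl) | CC1(C)O[C@@H]2CC[C@](C)(O)[C@H](C=C)[C@@]2(C)CC[C@H]1O | intermediate
29 | bis(trimethylsilyl) ether of 28 | CC1(C)O[C@@H]2CC[C@](C)(O[Si](C)(C)C)[C@H](C=C)[C@@]2(C)CC[C@H]1O[Si](C)(C)C | intermediate
30 | alkylzirconocene chloride from 29 | CC1(C)O[C@@H]2CC[C@](C)(O[Si](C)(C)C)[C@H](CC[Zr](Cl)(C3C=CC=C3)C3C=CC=C3)[C@@]2(C)CC[C@H]1O[Si](C)(C)C | intermediate
31 | left-half iodide (C13–I) | CC1(C)O[C@@H]2CC[C@](C)(O[Si](C)(C)C)[C@H](CCI)[C@@]2(C)CC[C@H]1O[Si](C)(C)C | intermediate
32 | left-half alkyllithium (C13–Li) | CC1(C)O[C@@H]2CC[C@](C)(O[Si](C)(C)C)[C@H](CC[Li])[C@@]2(C)CC[C@H]1O[Si](C)(C)C | intermediate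
33 | lithium alkoxide adduct (C14 carbinolate, C15=C16 enol ether; C14 epimers) | CC1(C)O[C@@H]2CC[C@](C)(O[Si](C)(C)C)[C@H](CCC3(O[Li])C(C)=C(OC)C[C@@H]4[C@@H](CC[C@@]4(C)O[Si](C)(C)C(C)(C)C)C3(C)C)[C@@]2(C)CC[C@H]1O[Si](C)(C)C | intermediate
34 | enone triol | CC1(C)O[C@@H]2CC[C@](C)(O)[C@H](CCC3=C(C)C(=O)C[C@@H]4[C@@H](CC[C@@]4(C)O)C3(C)C)[C@@]2(C)CC[C@H]1O | intermediate
35 | (16R)-allylic alcohol | CC1(C)O[C@@H]2CC[C@](C)(O)[C@H](CCC3=C(C)[C@H](O)C[C@@H]4[C@@H](CC[C@@]4(C)O)C3(C)C)[C@@]2(C)CC[C@H]1O | intermediate
36 | CNP0203623.2 | CC1(C)O[C@@H]2CC[C@](C)(O)[C@H](CC[C@@]34O[C@]3(C)[C@H](O)C[C@@H]3[C@@H](CC[C@@]3(C)O)C4(C)C)[C@@]2(C)CC[C@H]1O | target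

**Count and risks**

Total step count: 20. Longest linear sequence: 12 steps (steps 1–9, then 18–20).

Steps most likely to fail:

1. Step 5. The olefin insertion may show poor facial selectivity (methyl against silyloxy group on the convex face), so that C22 forms as a mixture relative to C19, and the trisubstituted olefin may insert sluggishly. Fallback, stereoconvergent, from 5 back to 9: the Pauson–Khand reaction would be run on the free alcohol 5 without regard to selectivity to give hydroxy enone F1 as a mixture of C22 epimers. Deprotonation with LiN(iPr)2 (2.2 equiv; the only γ-hydrogen is at C22) and kinetic α-protonation with AcOH at −78 °C would erase C22 and give the β,γ-unsaturated ketone F2 with a tetrasubstituted C18=C22 olefin. Hydrogenation with [Ir(cod)(PCy3)(py)]PF6, directed by the allylic tertiary hydroxyl, would add both hydrogens cis to the C19 oxygen and give the cis-fused hydroxy ketone F3, and silylation (t-BuMe2SiOSO2CF3, 2,6-lutidine) would give 9.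

2. Step 15. The hydroxyl may open the epoxide at C3 instead of C2 (6-exo attack, tetrahydropyran formation), or water may open it first. Fallback, olefin activation instead of epoxide opening, from 24 back to 26: alkenol 24 would be cyclized by intramolecular alkoxymercuration with Hg(OCOCF3)2 (Markovnikov attack of the C7 hydroxyl at C2), and exchange with NaCl would give organomercurial F4. Oxidative demercuration (NaBH4, O2, DMF) would give the C3 alcohols F5 as an epimer mixture, Dess–Martin oxidation the oxepan-3-one F6, and Corey–Bakshi–Shibata reduction ((S)-Me-CBS oxazaborolidine, BH3·SMe2) would set C3 and give 26.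

3. Step 18. The β-branched alkyllithium may enolize the substrate or fail to add at the hindered C14 carbonyl beside the quaternary C23, or it may be lost by protonation or coupling during the exchange. Fallback, alkynyl instead of alkyl nucleophile, from 29 back to 34: ozonolysis of the vinyl group of 29 (O3, then Me2S) would give aldehyde F7, and homologation with lithiated Me3SiCHN2 (Colvin rearrangement) the terminal alkyne F8. Its lithium acetylide (n-BuLi), a small and weakly basic nucleophile, would add to 15, and the same aqueous HF treatment would give enynone F9. Hydrogenation of the triple bond alone with RhCl(PPh3)3/H2 (the tetrasubstituted enone olefin is inert) would give 34.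

**Further compounds**

F1 | step 5 | (8R)-8-hydroxy-4,4,8-trimethylbicyclo[3.3.0]oct-1-en-3-one (C22 epimers) | CC1(C)C2CC[C@@](C)(O)C2=CC1=O
F2 | step 5 | (6R)-6-hydroxy-2,2,6-trimethylbicyclo[3.3.0]oct-1(5)-en-3-one | O=C1CC2=C(CC[C@@]2(C)O)C1(C)C
F3 | step 5 | (1R,5R,6R)-6-hydroxy-2,2,6-trimethylbicyclo[3.3.0]octan-3-one (cis-fused, H1, H5 and OH on one face) | CC1(C)[C@@H]2CC[C@@](C)(O)[C@@H]2CC1=O
F4 | step 15 | 3-(chloromercurio)oxepane ketal (C3 epimers) | CC1(C)O[C@@H]2CCC(OC)(OC)[C@H](C=C)[C@@]2(C)CCC1[Hg]Cl
F5 | step 15 | oxepan-3-ol ketal (C3 epimers) | CC1(C)O[C@@H]2CCC(OC)(OC)[C@H](C=C)[C@@]2(C)CCC1O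
F6 | step 15 | oxepan-3-one ketal | CC1(C)O[C@@H]2CCC(OC)(OC)[C@H](C=C)[C@@]2(C)CCC1=O
F7 | step 18 | left-half aldehyde (C12 formyl on C11) | CC1(C)O[C@@H]2CC[C@](C)(O[Si](C)(C)C)[C@H](C=O)[C@@]2(C)CC[C@H]1O[Si](C)(C)C
F8 | step 18 | left-half terminal alkyne (C12≡C13) | CC1(C)O[C@@H]2CC[C@](C)(O[Si](C)(C)C)[C@H](C#C)[C@@]2(C)CC[C@H]1O[Si](C)(C)C
F9 | step 18 | enynone triol (C12≡C13, C14=C15, C16=O) | CC1(C)O[C@@H]2CC[C@](C)(O)[C@H](C#CC3=C(C)C(=O)C[C@@H]4[C@@H](CC[C@@]4(C)O)C3(C)C)[C@@]2(C)CC[C@H]1O
A1 | direct plan | linear diepoxy enol silane with chlorocyclopentanol terminus | CC1(C)O[C@@H]1CC[C@@]1(C)O[C@@H]1CC/C(O[Si](C)(C)C(C)(C)C)=C/CC/C=C(\C)CC[C@@H]1[C@@H](CC[C@@]1(C)O)C(C)(C)Cl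
A2 | direct plan | tetracyclic keto diol (C10 ketone, C15=C16 olefin) | CC1(C)O[C@@H]2CCC(=O)[C@H](CC[C@H]3C(C)=CC[C@@H]4[C@@H](CC[C@@]4(C)O)C3(C)C)[C@@]2(C)CC[C@H]1O
A3 | direct plan | linalool-derived chlorocyclopentanol sulfone with the wrong C19 configuration | Cc1ccc(cc1)S(=O)(=O)C[C@@H]1[C@@H](CC[C@]1(C)O)C(C)(C)Cl
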